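**Plan**
- Cuts (side chain numbered C1' at the benzylic carbon to C9' next to the cyclohexene): first C1'–C2' between the benzylic CH2 and the vinyl CH, then C5'–C6' and the two C–CH3 bonds at C3' and C7'; the carboxyl is carried as a methyl ester.
- Chain half: both rings are bought; dihydro-β-ionone 1 gives the cyclohexene and C6'–C9', and the chain grows outward (methyl ketone to alkyne, methylalumination/iodination, homopropargyl coupling for C2'–C5', desilylation, second methylalumination/iodination) to the C19 (E,E)-dienyl iodide 11.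
- Arene half: methyl 3-formyl-4-hydroxybenzoate 12 becomes the O-Boc salicyl alcohol 14 in two steps; its formyl carbon is C1'.
- Union: the hydroxyl oxygen on C4 of the benzoate ring is ortho to the CH2 on C3, so the unit O–C4–C3–C1' can be unmasked as the o-quinone methide 18 (C4=O, C3=C1'H2). The alkenylmagnesium made from 11 adds to C1', the benzene ring re-forms, and ester hydrolysis gives 20.
- Stereochemistry: there is no stereocentre; both E alkenes come from syn Zr-catalysed methylalumination of terminal alkynes and are carried with retention through every later substitution at sp2 carbon.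

Key step: step 8

Remark: compounds 1, 6 and 12 are taken to be commercial; equivalents are intended amounts, not results.

**Step 1**
Reactants: 1 dihydro-β-ionone [4-(2,6,6-trimethylcyclohex-1-en-1-yl)butan-2-one]
Product: 3 terminal alkyne 2-(but-3-yn-1-yl)-1,3,3-trimethylcyclohex-1-ene, via enol phosphate 2 (not isolated)
Conditions: LDA (1.05 equiv), THF, −78 °C; ClP(O)(OEt)2, −78 °C → rt; then LDA (2.3 equiv), THF, −78 °C → rt; H2O
Reagents that add atoms: none
Why: LDA removes a proton from the less hindered methyl group under kinetic control, O-phosphorylation traps the terminal enolate as 2, and further LDA eliminates diethyl phosphate to the acetylide (Negishi conversion of a methyl ketone into a terminal alkyne), the tetrasubstituted ring alkene being inert to amide base.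

**Step 2**
Reactants: 3 terminal alkyne 2-(but-3-yn-1-yl)-1,3,3-trimethylcyclohex-1-ene
Product: 5 alkenyl iodide 2-[(3E)-4-iodo-3-methylbut-3-en-1-yl]-1,3,3-trimethylcyclohex-1-ene, via alkenylalane 4 (not isolated)
Conditions: AlMe3 (2 equiv), Cp2ZrCl2 (0.25 equiv), CH2Cl2, 0 °C → rt; then I2, THF, −30 → 0 °C
Reagents that add atoms: trimethylaluminium, C[Al](C)C; iodine, II
Why: Negishi Zr-catalysed methylalumination adds CH3 and Al syn across the terminal alkyne with aluminium on the terminal carbon, and iodinolysis of the C–Al bond of 4 goes with retention, which sets the C6'=C7' alkene as E; the tetrasubstituted ring alkene does not carbometalate.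

**Step 3**
Reactants: 5 alkenyl iodide 2-[(3E)-4-iodo-3-methylbut-3-en-1-yl]-1,3,3-trimethylcyclohex-1-ene; 6 (4-bromobut-1-yn-1-yl)trimethylsilane
Product: 8 silyl enyne trimethyl[(5E)-6-methyl-8-(2,6,6-trimethylcyclohex-1-en-1-yl)oct-5-en-1-yn-1-yl]silane, via homopropargylzinc bromide 7 (not isolated)
Conditions: 6, Zn dust, LiCl, THF, 40 °C; then 5, Pd(PPh3)4 (5 mol %), THF, rt
Reagents that add atoms: none
Why: Negishi coupling, in which oxidative addition of the alkenyl iodide to zerovalent palladium, transmetalation from the primary alkylzinc 7 (from LiCl-promoted zinc insertion into 6) and reductive elimination form the sp2–sp3 bond C5'–C6' with retention of the E geometry, the silyl group blocking the alkyne terminus.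

**Step 4**
Reactants: 8 silyl enyne trimethyl[(5E)-6-methyl-8-(2,6,6-trimethylcyclohex-1-en-1-yl)oct-5-en-1-yn-1-yl]silane
Product: 9 terminal enyne 1,3,3-trimethyl-2-[(3E)-3-methyloct-3-en-7-yn-1-yl]cyclohex-1-ene
Conditions: K2CO3, MeOH–THF, rt
Reagents that add atoms: none
Why: Methoxide-mediated protodesilylation cleaves only the sp-bound C–Si bond and leaves both alkenes untouched.

**Step 5**
Reactants: 9 terminal enyne 1,3,3-trimethyl-2-[(3E)-3-methyloct-3-en-7-yn-1-yl]cyclohex-1-ene
Product: 11 dienyl iodide 2-[(3E,7E)-8-iodo-3,7-dimethylocta-3,7-dien-1-yl]-1,3,3-trimethylcyclohex-1-ene, via alkenylalane 10 (not isolated)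
Conditions: AlMe3 (2 equiv), Cp2ZrCl2 (0.25 equiv), CH2Cl2, 0 °C → rt; then I2, THF, −30 → 0 °C
Reagents that add atoms: trimethylaluminium, C[Al](C)C; iodine, II
Why: A second Negishi methylalumination, regio- and syn-selective as in step 2 and unaffected by the remote trisubstituted alkene, followed by retentive iodinolysis of 10, sets the C2'=C3' alkene as E.

**Step 6**
Reactants: 12 methyl 3-formyl-4-hydroxybenzoate
Product: 13 aryl carbonate methyl 4-[(tert-butoxycarbonyl)oxy]-3-formylbenzoate
Conditions: Boc2O (1.1 equiv), i-Pr2NEt, DMAP (5 mol %), CH2Cl2, 0 °C → rt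
Reagents that add atoms: di-tert-butyl dicarbonate, CC(C)(C)OC(=O)OC(=O)OC(C)(C)C
Why: DMAP-catalysed O-acylation of the acidic phenol installs the aryl tert-butyl carbonate that serves as the relay leaving group of the key step; aldehyde and ester do not react.

**Step 7**
Reactants: 13 aryl carbonate methyl 4-[(tert-butoxycarbonyl)oxy]-3-formylbenzoate
Product: 14 O-Boc salicyl alcohol methyl 4-[(tert-butoxycarbonyl)oxy]-3-(hydroxymethyl)benzoate
Conditions: BH3·THF (1.0 equiv), THF, −10 → 0 °C; pH 7 buffer
Reagents that add atoms: none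
Why: Electrophilic borane reduces the aldehyde far faster than the ester or carbonate (chemoselective carbonyl reduction), and since no free alkoxide arises under these neutral conditions the Boc group should stay on the phenolic oxygen until step 8.

**Step 8**
Reactants: 11 dienyl iodide 2-[(3E,7E)-8-iodo-3,7-dimethylocta-3,7-dien-1-yl]-1,3,3-trimethylcyclohex-1-ene; 14 O-Boc salicyl alcohol methyl 4-[(tert-butoxycarbonyl)oxy]-3-(hydroxymethyl)benzoate
Product: 19 methyl 3-[(2E,6E)-3,7-dimethyl-9-(2,6,6-trimethylcyclohex-1-en-1-yl)nona-2,6-dien-1-yl]-4-hydroxybenzoate, via alkenyllithium 15 (not isolated), via alkenylmagnesium bromide 16 (not isolated), via magnesium aryloxide 17 (not isolated), via o-quinone methide 18 (not isolated)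
Conditions: 11 (1.3 equiv), t-BuLi (2.0 equiv per 11), Et2O, −78 °C, then MgBr2·OEt2, −78 → 0 °C; separately 14 (1.0 equiv), t-BuMgCl (1.0 equiv), Et2O–toluene, −78 °C; add the solution of 16 at −78 °C, then → rt; aq NH4Cl
Reagents that add atoms: none
Why: t-BuMgCl deprotonates the benzylic alcohol of 14, the alkoxide takes the Boc group from the phenolic oxygen through a six-membered tetrahedral intermediate, and the magnesium aryloxide 17 expels tert-butyl carbonate by 1,4-elimination to give o-quinone methide 18, which the alkenylmagnesium bromide 16 captures by 1,4-addition at the exocyclic CH2 with return of the benzene ring. The closest known reaction type is the anionic generation of o-quinone methides from o-OBoc salicyl alcohols and their trapping by Grignard reagents to give ortho-alkylated phenols. No ring is closed and no stereocentre is formed; the E geometry at C2'=C3' is carried from 11 because iodine–lithium exchange, transmetalation to magnesium and the C–C bond formation all proceed with retention at the sp2 carbon. The step needs attack at the methylene carbon in preference to attack on the ester or carbonate carbonyl and to self-condensation of 18. This is secured because the aryloxide para to the ester deactivates the ester, 18 forms only on warming with magnesium present and hence in the presence of excess 16, and the exocyclic methylene of 18 is by far the strongest electrophile. The place of the new bond (ortho to the hydroxyl, mono-alkylation, no O-alkylation) is fixed by the CH2OH group of 14 and not by any selectivity of the arene.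

**Step 9**
Reactants: 19 methyl 3-[(2E,6E)-3,7-dimethyl-9-(2,6,6-trimethylcyclohex-1-en-1-yl)nona-2,6-dien-1-yl]-4-hydroxybenzoate
Product: 20 cacospongin D [4-hydroxy-3-[(2E,6E)-3,7-dimethyl-9-(2,6,6-trimethylcyclohex-1-en-1-yl)nona-2,6-dien-1-yl]benzoic acid]
Conditions: LiOH (6 equiv), THF–MeOH–H2O, 50 °C; then 1 M HCl, 0 °C, to pH 3
Reagents that add atoms: lithium hydroxide, [Li+].[OH-]
Why: Saponification (BAc2 ester hydrolysis) with excess hydroxide is slowed but not stopped by the para aryloxide, base cannot isomerise or cyclise the alkenes, and brief cold acidification avoids acid-induced chroman formation from the ortho-allyl phenol.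

**Compound list**
1 | dihydro-β-ionone [4-(2,6,6-trimethylcyclohex-1-en-1-yl)butan-2-one] | CC1=C(CCC(C)=O)C(C)(C)CCC1 | starting material
2 | diethyl 4-(2,6,6-trimethylcyclohex-1-en-1-yl)but-1-en-2-yl phosphate | CC1=C(CCC(=C)OP(=O)(OCC)OCC)C(C)(C)CCC1 | intermediate
3 | 2-(but-3-yn-1-yl)-1,3,3-trimethylcyclohex-1-ene | CC1=C(CCC#C)C(C)(C)CCC1 | intermediate
4 | dimethyl[(1E)-2-methyl-4-(2,6,6-trimethylcyclohex-1-en-1-yl)but-1-en-1-yl]alumane | CC1=C(CC/C(C)=C/[Al](C)C)C(C)(C)CCC1 | intermediate
5 | 2-[(3E)-4-iodo-3-methylbut-3-en-1-yl]-1,3,3-trimethylcyclohex-1-ene | CC1=C(CC/C(C)=C/I)C(C)(C)CCC1 | intermediate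
6 | (4-bromobut-1-yn-1-yl)trimethylsilane | C[Si](C)(C)C#CCCBr | starting material
7 | bromo[4-(trimethylsilyl)but-3-yn-1-yl]zinc | C[Si](C)(C)C#CCC[Zn]Br | intermediate
8 | trimethyl[(5E)-6-methyl-8-(2,6,6-trimethylcyclohex-1-en-1-yl)oct-5-en-1-yn-1-yl]silane | CC1=C(CC/C(C)=C/CCC#C[Si](C)(C)C)C(C)(C)CCC1 | intermediate
9 | 1,3,3-trimethyl-2-[(3E)-3-methyloct-3-en-7-yn-1-yl]cyclohex-1-ene | CC1=C(CC/C(C)=C/CCC#C)C(C)(C)CCC1 | intermediate
10 | [(1E,5E)-2,6-dimethyl-8-(2,6,6-trimethylcyclohex-1-en-1-yl)octa-1,5-dien-1-yl]dimethylalumane | CC1=C(CC/C(C)=C/CC/C(C)=C/[Al](C)C)C(C)(C)CCC1 | intermediate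
11 | 2-[(3E,7E)-8-iodo-3,7-dimethylocta-3,7-dien-1-yl]-1,3,3-trimethylcyclohex-1-ene | CC1=C(CC/C(C)=C/CC/C(C)=C/I)C(C)(C)CCC1 | intermediate
12 | methyl 3-formyl-4-hydroxybenzoate | COC(=O)c1ccc(O)c(C=O)c1 | starting material
13 | methyl 4-[(tert-butoxycarbonyl)oxy]-3-formylbenzoate | COC(=O)c1ccc(OC(=O)OC(C)(C)C)c(C=O)c1 | intermediate
14 | methyl 4-[(tert-butoxycarbonyl)oxy]-3-(hydroxymethyl)benzoate | COC(=O)c1ccc(OC(=O)OC(C)(C)C)c(CO)c1 | intermediate
15 | [(1E,5E)-2,6-dimethyl-8-(2,6,6-trimethylcyclohex-1-en-1-yl)octa-1,5-dien-1-yl]lithium | CC1=C(CC/C(C)=C/CC/C(C)=C/[Li])C(C)(C)CCC1 | intermediate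
16 | bromo[(1E,5E)-2,6-dimethyl-8-(2,6,6-trimethylcyclohex-1-en-1-yl)octa-1,5-dien-1-yl]magnesium | CC1=C(CC/C(C)=C/CC/C(C)=C/[Mg]Br)C(C)(C)CCC1 | intermediate
17 | chloromagnesium 2-{[(tert-butoxycarbonyl)oxy]methyl}-4-(methoxycarbonyl)phenolate | COC(=O)c1ccc(O[Mg]Cl)c(COC(=O)OC(C)(C)C)c1 | intermediate
18 | methyl 3-methylidene-4-oxocyclohexa-1,5-diene-1-carboxylate (o-quinone methide) | COC(=O)C1=CC(=C)C(=O)C=C1 | intermediate
19 | methyl 3-[(2E,6E)-3,7-dimethyl-9-(2,6,6-trimethylcyclohex-1-en-1-yl)nona-2,6-dien-1-yl]-4-hydroxybenzoate | CC1=C(CC/C(C)=C/CC/C(C)=C/Cc2cc(C(=O)OC)ccc2O)C(C)(C)CCC1 | intermediate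
20 | cacospongin D [4-hydroxy-3-[(2E,6E)-3,7-dimethyl-9-(2,6,6-trimethylcyclohex-1-en-1-yl)nona-2,6-dien-1-yl]benzoic acid] | CC1=C(CC/C(C)=C/CC/C(C)=C/Cc2cc(C(=O)O)ccc2O)C(C)(C)CCC1 | target

**Count**
Total steps: 9. Longest linear sequence: 7 (steps 1, 2, 3, 4, 5, 8, 9); steps 6 and 7 form the two-step arene branch.

**Steps most likely to fail**

Step 8 (key step). The ester-stabilised aryloxide may expel the carbonate only slowly, so that the o-quinone methide forms late and oligomerises. The alkenylmagnesium may also be lost by attack on the ester or carbonate carbonyl or by protonation. The fallback makes the same bond by sp2–sp3 cross-coupling and sets out from 14 and 11. Appel bromination of 14 (CBr4, PPh3, CH2Cl2, 0 °C, neutral so that the carbonate does not shift) would give methyl 3-(bromomethyl)-4-[(tert-butoxycarbonyl)oxy]benzoate F1. Iodine–lithium exchange on 11 (t-BuLi, Et2O, −78 °C, through 15) and ZnBr2 would give the alkenylzinc bromide F2. Negishi coupling of F1 with F2 under Pd(PPh3)4 in THF would give the Boc-protected ester methyl 4-[(tert-butoxycarbonyl)oxy]-3-[(2E,6E)-3,7-dimethyl-9-(2,6,6-trimethylcyclohex-1-en-1-yl)nona-2,6-dien-1-yl]benzoate F3. LiOH in THF–MeOH–H2O would then cleave the aryl carbonate and the methyl ester in one operation, and the route is rejoined at 20.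

Step 7. During reduction or work-up the carbonate may shift from the phenolic to the benzylic oxygen and be lost early, with over-reduction of the benzylic position, or the ester may be partly reduced. The fallback moves the hydride step ahead of the carbonate and sets out from 12. NaBH4 in MeOH at 0 °C would give methyl 4-hydroxy-3-(hydroxymethyl)benzoate F4. Boc2O with i-Pr2NEt in CH2Cl2 at 0 °C, without DMAP, should acylate only the far more acidic phenol, and the route is rejoined at 14.

Step 3. Zinc insertion into 6 may be sluggish, and the homopropargylzinc may be lost by protodezincation or homocoupling before it transmetalates. The fallback brings in the same four carbons by alkylation instead of cross-coupling and sets out from 5. t-BuLi (Et2O, −78 °C) would give the alkenyllithium [(1E)-2-methyl-4-(2,6,6-trimethylcyclohex-1-en-1-yl)but-1-en-1-yl]lithium F5. Paraformaldehyde would give the allylic alcohol (2E)-3-methyl-5-(2,6,6-trimethylcyclohex-1-en-1-yl)pent-2-en-1-ol F6. PBr3 (Et2O, 0 °C) would give the allylic bromide 2-[(3E)-5-bromo-3-methylpent-3-en-1-yl]-1,3,3-trimethylcyclohex-1-ene F7. SN2 displacement with [3-(trimethylsilyl)prop-2-yn-1-yl]lithium F8 (from 1-(trimethylsilyl)propyne and n-BuLi, THF, −78 °C) rejoins the route at 8.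

**Further compounds**
F1 | step 8 | methyl 3-(bromomethyl)-4-[(tert-butoxycarbonyl)oxy]benzoate | COC(=O)c1ccc(OC(=O)OC(C)(C)C)c(CBr)c1
F2 | step 8 | bromo[(1E,5E)-2,6-dimethyl-8-(2,6,6-trimethylcyclohex-1-en-1-yl)octa-1,5-dien-1-yl]zinc | CC1=C(CC/C(C)=C/CC/C(C)=C/[Zn]Br)C(C)(C)CCC1
F3 | step 8 | methyl 4-[(tert-butoxycarbonyl)oxy]-3-[(2E,6E)-3,7-dimethyl-9-(2,6,6-trimethylcyclohex-1-en-1-yl)nona-2,6-dien-1-yl]benzoate | CC1=C(CC/C(C)=C/CC/C(C)=C/Cc2cc(C(=O)OC)ccc2OC(=O)OC(C)(C)C)C(C)(C)CCC1
F4 | step 7 | methyl 4-hydroxy-3-(hydroxymethyl)benzoate | COC(=O)c1ccc(O)c(CO)c1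
F5 | step 3 | [(1E)-2-methyl-4-(2,6,6-trimethylcyclohex-1-en-1-yl)but-1-en-1-yl]lithium | CC1=C(CC/C(C)=C/[Li])C(C)(C)CCC1
F6 | step 3 | (2E)-3-methyl-5-(2,6,6-trimethylcyclohex-1-en-1-yl)pent-2-en-1-ol | CC1=C(CC/C(C)=C/CO)C(C)(C)CCC1
F7 | step 3 | 2-[(3E)-5-bromo-3-methylpent-3-en-1-yl]-1,3,3-trimethylcyclohex-1-ene | CC1=C(CC/C(C)=C/CBr)C(C)(C)CCC1
F8 | step 3 | [3-(trimethylsilyl)prop-2-yn-1-yl]lithium | [Li]CC#C[Si](C)(C)C
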